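**Retrosynthetic overview**
1. O–C11 aryl ether: Mitsunobu coupling of umbelliferone with a primary homoallylic alcohol (last step).
2. C9–C11 (key bond, sets C9 and leaves the C7=C8 alkene): visible-light photoredox/chromium Barbier hydroxymethylation of a bicyclic allylic bromide with CH2O.
3. Ring A (the only ring that is made): C3–C4 bond by iron-hydride HAT radical cyclisation of an isopropenyl group onto a nitrile, which gives the 4,4-dimethyl-3-ketone directly.
4. C10 quaternary centre: α'-methylation, then cyanoethylation of (S)-carvone. The carvone ring is ring B (bought); its stereocentre becomes C5 and relays to C10 and then C9.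

Assumption: the target is taken exactly as drawn, i.e. (5S,9S,10R) in drimane numbering (C3 ketone, C4 gem-dimethyl, C5/C10 trans ring fusion, C7=C8, C11 on C9 anti to the C10 methyl); positions below use this numbering.

**Step 1**
Reactants: 1 (S)-(+)-carvone
Product: 2 (5S,6R)-2,6-dimethyl-5-(prop-1-en-2-yl)cyclohex-2-en-1-one (6-methylcarvone; major trans epimer shown, the C6 epimer mixture is carried on)
Conditions: LiN(iPr)2 (1.1 equiv), THF, −78 °C; MeI, −78 to 0 °C
Reagents that add atoms: iodomethane, CI
Why: Kinetic α'-deprotonation gives the cross-conjugated lithium dienolate, which is methylated at C6 (enolate alkylation); the new centre is re-enolised in step 2, so its configuration does not matter.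

**Step 2**
Reactants: 2 6-methylcarvone
Product: 3 3-[(1R,6R)-1,3-dimethyl-2-oxo-6-(prop-1-en-2-yl)cyclohex-3-en-1-yl]propanenitrile (methyl cis, cyanoethyl trans to isopropenyl)
Conditions: LiN(iPr)2 (1.1 equiv), THF, −78 °C; acrylonitrile (1.2 equiv), −78 to −40 °C; AcOH quench
Reagents that add atoms: acrylonitrile, C=CC#N
Why: Michael addition (cyanoethylation) of the tetrasubstituted lithium enolate; the acceptor approaches anti to the neighbouring isopropenyl group fixed by the carvone stereocentre, which sets the quaternary centre (future C10) with the relative configuration needed for a trans-decalin.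

**Step 3**
Reactants: 3 enone nitrile
Product: 4 3-[(1R,2R,6R)-2-hydroxy-1,3-dimethyl-6-(prop-1-en-2-yl)cyclohex-3-en-1-yl]propanenitrile (major carbinol epimer shown)
Conditions: NaBH4, CeCl3·7H2O, MeOH, −20 °C
Reagents that add atoms: none
Why: Luche 1,2-reduction is selective for the enone carbonyl over nitrile and alkenes; hydride enters anti to the axial methyl, but the carbinol configuration is irrelevant because this centre is re-made in step 6.

**Step 4**
Reactants: 4 allylic alcohol nitrile
Product: 6 (4aR,5R,8aS)-5-hydroxy-1,1,4a,6-tetramethyl-3,4,4a,5,8,8a-hexahydronaphthalen-2(1H)-one (trans-fused), via ketimine 5 (not isolated)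
Conditions: Fe(acac)3 (30 mol%), PhSiH3 (3 equiv), EtOH, 60 °C, 0.02 M; then 1 M aq. HCl, THF, 0 °C to rt
Reagents that add atoms: water, O
Why: Mukaiyama-type MHAT places H on the isopropenyl CH2 (the 1,1-disubstituted alkene reacts before the trisubstituted one); the tertiary radical closes ring A by 6-exo-dig addition to the nitrile, and the imine is hydrolysed to the gem-dimethyl ketone. No new stereocentre forms: the trans fusion is dictated by the existing C5 and C10 centres.

**Step 5**
Reactants: 6 bicyclic hydroxy ketone
Product: 7 (4aS,8aS)-7-bromo-1,1,4a,6-tetramethyl-3,4,4a,7,8,8a-hexahydronaphthalen-2(1H)-one (transposed allylic bromide, C7 epimers; used crude)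
Conditions: PBr3 (0.4 equiv), pyridine (10 mol%), Et2O, −10 to 0 °C
Reagents that add atoms: phosphorus tribromide, BrP(Br)Br
Why: Allylic bromination with SN2' transposition away from the neopentyl carbinol carbon; both C7 epimers and any untransposed regioisomer converge on the same allyl radical in step 6.

**Step 6**
Reactants: 7 allylic bromide
Product: 8 (4aR,5S,8aS)-5-(hydroxymethyl)-1,1,4a,6-tetramethyl-3,4,4a,5,8,8a-hexahydronaphthalen-2(1H)-one (CH2OH axial, anti to the angular methyl)
Conditions: CrCl2 (10 mol%), 4CzIPN (2 mol%), Hantzsch ester (1.5 equiv), NaHCO3 (2 equiv), CH2O (5 equiv, THF solution cracked from paraformaldehyde), THF/DMF 4:1, 450 nm LEDs, rt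
Reagents that add atoms: formaldehyde, C=O
Why: Proposed new method: a photoredox-driven, chromium-catalysed Barbier hydroxymethylation in which excited 4CzIPN is quenched by the Hantzsch ester and the reduced dye returns trivalent chromium to divalent chromium; divalent chromium abstracts bromine from either bromide isomer, a second divalent chromium captures the C7–C8–C9 allyl radical as an η1-allyl chromium at the less hindered C7, and this adds to CH2O at C9 through a closed six-membered transition state on the face anti to the axial C10 methyl, giving the axial C11, the C9 stereocentre and the C7=C8 alkene (the aldehyde-selective allyl chromium leaves the hindered C3 ketone alone); the closest known chemistry is the thermal catalytic Nozaki–Hiyama allylation and photoredox/chromium aldehyde allylations that make the allyl radical from alkenes or dienes, none shown with formaldehyde or a γ-neopentyl cyclic allyl bromide.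

**Step 7**
Reactants: 8 primary alcohol; 9 umbelliferone (7-hydroxy-2H-chromen-2-one)
Product: 10 7-{[(1S,4aS,8aR)-2,5,5,8a-tetramethyl-6-oxo-1,4,4a,5,6,7,8,8a-octahydronaphthalen-1-yl]methoxy}-2H-chromen-2-one (target)
Conditions: PPh3, DIAD, THF, 0 to 40 °C
Reagents that add atoms: none
Why: Mitsunobu etherification of an acidic phenol (pKa about 7.8) at the primary C11; no stereocentre is touched and the ketone and alkene are inert.

**Compound list**
1 | (S)-(+)-carvone, (5S)-2-methyl-5-(prop-1-en-2-yl)cyclohex-2-en-1-one | CC1=CC[C@H](C(C)=C)CC1=O | starting material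
2 | (5S,6R)-2,6-dimethyl-5-(prop-1-en-2-yl)cyclohex-2-en-1-one (major epimer) | CC1=CC[C@H](C(C)=C)[C@@H](C)C1=O | intermediate
3 | 3-[(1R,6R)-1,3-dimethyl-2-oxo-6-(prop-1-en-2-yl)cyclohex-3-en-1-yl]propanenitrile | CC1=CC[C@H](C(C)=C)[C@@](C)(CCC#N)C1=O | intermediate
4 | 3-[(1R,2R,6R)-2-hydroxy-1,3-dimethyl-6-(prop-1-en-2-yl)cyclohex-3-en-1-yl]propanenitrile (major epimer) | CC1=CC[C@H](C(C)=C)[C@@](C)(CCC#N)[C@@H]1O | intermediate
5 | ketimine: the 2-imino (N–H) analogue of 6, same configuration at all centres | CC1=CC[C@@H]2C(C)(C)C(=N)CC[C@@]2(C)[C@@H]1O | intermediate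
6 | (4aR,5R,8aS)-5-hydroxy-1,1,4a,6-tetramethyl-3,4,4a,5,8,8a-hexahydronaphthalen-2(1H)-one | CC1=CC[C@@H]2C(C)(C)C(=O)CC[C@@]2(C)[C@@H]1O | intermediate
7 | (4aS,8aS)-7-bromo-1,1,4a,6-tetramethyl-3,4,4a,7,8,8a-hexahydronaphthalen-2(1H)-one (C7 epimers) | BrC1C[C@@H]2C(C)(C)C(=O)CC[C@@]2(C)C=C1C | intermediate
8 | (4aR,5S,8aS)-5-(hydroxymethyl)-1,1,4a,6-tetramethyl-3,4,4a,5,8,8a-hexahydronaphthalen-2(1H)-one | CC1=CC[C@@H]2C(C)(C)C(=O)CC[C@@]2(C)[C@H]1CO | intermediate
9 | umbelliferone, 7-hydroxy-2H-chromen-2-one | Oc1ccc2ccc(=O)oc2c1 | starting material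
10 | 7-{[(1S,4aS,8aR)-2,5,5,8a-tetramethyl-6-oxo-1,4,4a,5,6,7,8,8a-octahydronaphthalen-1-yl]methoxy}-2H-chromen-2-one | CC1=CC[C@@H]2C(C)(C)C(=O)CC[C@@]2(C)[C@H]1COc1ccc2ccc(=O)oc2c1 | target

**Step count**
Total steps: 7. Longest linear sequence: 7 (1 to 10); 9 enters in step 7.

**Steps most likely to fail, with fallbacks**

Step 6 (the new step). Risks are attack at C7 instead of the neopentyl C9, hydrodebromination by the Hantzsch ester, and slow chromium turnover. The fallback uses known chemistry and sets out from bromide 7: photoredox catalysis is dropped for a stoichiometric organoindium Barbier reaction (In powder, 37% aq. CH2O, THF/H2O, rt). The fluxional allylindium adds formaldehyde γ-selectively through the same closed transition state, so the same face is expected. It comes back to the route at alcohol 8 and makes no compound outside the list (F0).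

Step 4. The 6-exo nitrile cyclisation is slow, so the tertiary radical may be reduced to isopropyl first. The fallback sets out from 4. Markovnikov hydrochlorination (Fe2(C2O4)3·6H2O, NaBH4, TsCl, EtOH/H2O, 0 °C) gives 3-[(1R,2R,6S)-6-(2-chloropropan-2-yl)-2-hydroxy-1,3-dimethylcyclohex-3-en-1-yl]propanenitrile F3. Syringe-pump addition of (Me3Si)3SiH with AIBN in benzene at 80 °C then runs a chain cyclisation onto the nitrile at low hydride concentration, giving ketimine 5. HCl hydrolysis brings it back to the route at 6.

Step 2. Acrylonitrile may polymerise under the lithium enolate, and the diastereoselectivity may be modest. The fallback sets out from 2. Michael addition to methyl acrylate (LiN(iPr)2, THF, −78 °C) gives methyl 3-[(1R,6R)-1,3-dimethyl-2-oxo-6-(prop-1-en-2-yl)cyclohex-3-en-1-yl]propanoate F1. Ammonolysis (NH3, MeOH, 50 °C, sealed) gives 3-[(1R,6R)-1,3-dimethyl-2-oxo-6-(prop-1-en-2-yl)cyclohex-3-en-1-yl]propanamide F2. Dehydration ((CF3CO)2O, pyridine, CH2Cl2, 0 °C) brings it back to the route at nitrile 3.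

**Further compounds**
F1 | step 2 | methyl 3-[(1R,6R)-1,3-dimethyl-2-oxo-6-(prop-1-en-2-yl)cyclohex-3-en-1-yl]propanoate | CC1=CC[C@H](C(C)=C)[C@@](C)(CCC(=O)OC)C1=O
F2 | step 2 | 3-[(1R,6R)-1,3-dimethyl-2-oxo-6-(prop-1-en-2-yl)cyclohex-3-en-1-yl]propanamide | CC1=CC[C@H](C(C)=C)[C@@](C)(CCC(N)=O)C1=O
F3 | step 4 | 3-[(1R,2R,6S)-6-(2-chloropropan-2-yl)-2-hydroxy-1,3-dimethylcyclohex-3-en-1-yl]propanenitrile | CC1=CC[C@H](C(C)(C)Cl)[C@@](C)(CCC#N)[C@@H]1O
F0 | step 6 | none | none
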